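**Strategy.** Everything rests on cutting C6'–C7' at the saturated ring B (primed atoms). The feature exploited is that C6' lies in ring B between the quaternary C1' and the stereogenic C5' and opens the diene C6'=C7'–C8'=C9', which is what a but-2-yne-1,4-diol oxygenated at C6' and C9' becomes once both oxygens are removed reductively. In one operation a cerium acetylide adds to the carbonyl of (S)-2,2,6-trimethylcyclohexanone, joining the hindered ring carbon to C7' without enolising C5'. The precursors are this ketone and a C5 alkynol acetal whose acetal carbon becomes C10'. Reductive 1,4-elimination, ylide homologations and a C21 + C19 Wittig union with the ring A half finish the polyene.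

Key step: step 3

Remark on the chemistry: carotenoid numbering is used (unprimed = half with the ring A bond C4=C5, primed = half with saturated ring B). The target is read as all-E (5'S,6E,6'E)-4,5'-retro-β,β-carotene. Step 1 assumes an ene-reductase whose active site protonates C2 of 1 on the face leading to the (S)-ketone, the sense being checked on 2 before use.

**Step 1**
Reactants: 1 2,6,6-trimethylcyclohex-2-en-1-one
Product: 2 (6S)-2,2,6-trimethylcyclohexan-1-one
Conditions: ene-reductase (old yellow enzyme family, (S)-selective), NADP+ (cat.), D-glucose, glucose dehydrogenase, KH2PO4/K2HPO4 buffer pH 7, 30 °C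
Reagents that add atoms: none
Why: Ene-reductase conjugate reduction, in which the reduced flavin delivers hydride to C3 and an active-site tyrosine protonates C2 on the opposite face, so the C2 stereocentre (later C5') is set by the binding mode of the enzyme, chosen here for (S).

**Step 2**
Reactants: 3 pyruvaldehyde dimethyl acetal (1,1-dimethoxypropan-2-one); 4 ethynylmagnesium bromide
Product: 5 1,1-dimethoxy-2-methylbut-3-yn-2-ol (racemic)
Conditions: THF, 0 °C to rt; aq. NH4Cl
Reagents that add atoms: none
Why: Grignard 1,2-addition of an acetylide to an unhindered α,α-dialkoxy ketone; the new carbinol centre forms racemic and is erased in step 4.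

**Step 3**
Reactants: 2 (6S)-2,2,6-trimethylcyclohexan-1-one; 5 1,1-dimethoxy-2-methylbut-3-yn-2-ol
Product: 8 (6S)-1-(3-hydroxy-4,4-dimethoxy-3-methylbut-1-yn-1-yl)-2,2,6-trimethylcyclohexan-1-ol as a mixture of carbinol epimers, via dilithium salt 6 (not isolated), via cerium acetylide 7 (not isolated)
Conditions: 5 (1.5 equiv), n-BuLi (3.0 equiv), THF, −78 °C; anhydrous CeCl3 (1.6 equiv), −78 °C; then 2, −78 to −30 °C; aq. NH4Cl
Reagents that add atoms: none
Why: Double deprotonation of 5 gives the lithium alkoxide acetylide 6, which transmetallates to CeCl3, and the resulting alkynylcerium 7 adds through a four-centre, Lewis-acid-assisted transition state to the carbonyl carbon of 2, making the C6'–C7' bond; the closest known reaction type is the organocerium 1,2-addition of acetylides to hindered, enolisable ketones. No ring is closed. The new carbinol centre C6' arises under substrate control (the linear nucleophile passes the axial C1' methyl, probably anti to the C5' methyl) and C9' enters racemic, but neither matters because both oxygens leave in step 4. The only existing stereocentre, C5', carries the single α-hydrogen of the ketone, so the selectivity required is carbonyl addition over enolisation. Substrate and reagent together should secure it: C1' is quaternary and offers no proton, the C5' hydrogen is tertiary and shielded, the sp nucleophile is slim, and the oxophilic, weakly basic cerium reagent activates C=O instead of abstracting that proton. An excess of 7 over 2 and a cold quench should keep the C5' configuration intact.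

**Step 4**
Reactants: 8 (6S)-1-(3-hydroxy-4,4-dimethoxy-3-methylbut-1-yn-1-yl)-2,2,6-trimethylcyclohexan-1-ol
Product: 10 (1E,6S)-1-[(2E)-4,4-dimethoxy-3-methylbut-2-en-1-ylidene]-2,2,6-trimethylcyclohexane (chain syn to C5'), via allenol 9 (not isolated)
Conditions: LiAlH4 (4 equiv), THF, 0 °C to reflux; H2O, aq. NaOH
Reagents that add atoms: none
Why: Whiting-type reductive 1,4-elimination of a but-2-yne-1,4-diol, in which alkoxide-directed trans-hydroalumination, loss of the first aluminate oxygen to allenol 9 (either order of oxygen loss converges) and a second hydride delivery with loss of the other oxygen should give the diene without a cation at C6', so C5' stays (S) and the exocyclic bond settles on the less strained E isomer with C8' syn to C5'.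

**Step 5**
Reactants: 10 (1E,6S)-1-[(2E)-4,4-dimethoxy-3-methylbut-2-en-1-ylidene]-2,2,6-trimethylcyclohexane
Product: 11 (2E)-2-methyl-4-[(1E,6S)-2,2,6-trimethylcyclohexylidene]but-2-enal (C14 aldehyde of ring B, CHO = C10')
Conditions: pyridinium p-toluenesulfonate (cat.), acetone/H2O, rt
Reagents that add atoms: water, O
Why: Acid-catalysed hydrolysis of an allylic dimethyl acetal through a diene-stabilised oxocarbenium ion, fast enough under this weak acid that neither migration of C6'=C7' into the ring nor dienolisation towards C5' should compete.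

**Step 6**
Reactants: 11 (2E)-2-methyl-4-[(1E,6S)-2,2,6-trimethylcyclohexylidene]but-2-enal; 12 (triphenylphosphoranylidene)acetaldehyde
Product: 13 (2E,4E)-4-methyl-6-[(1E,6S)-2,2,6-trimethylcyclohexylidene]hexa-2,4-dienal (C16 aldehyde, CHO = C12')
Conditions: 12 (1.0 equiv), toluene, 60 °C
Reagents that add atoms: none
Why: Wittig olefination with a formyl-stabilised ylide, E-selective at C10'=C11' and run under neutral conditions so that the vinylogously acidic C5'–H sees no base, with the ylide held to one equivalent to limit a second homologation.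

**Step 7**
Reactants: 13 (2E,4E)-4-methyl-6-[(1E,6S)-2,2,6-trimethylcyclohexylidene]hexa-2,4-dienal; 14 2-(triphenylphosphoranylidene)propanal
Product: 15 (2E,4E,6E)-2,6-dimethyl-8-[(1E,6S)-2,2,6-trimethylcyclohexylidene]octa-2,4,6-trienal (C19 aldehyde, CHO = C14')
Conditions: toluene, 70 °C
Reagents that add atoms: none
Why: Wittig olefination with the α-methyl formyl-stabilised ylide should give the E trisubstituted C12'=C13' bond, and the α-branched enal formed is too unreactive to be homologated again.

**Step 8**
Reactants: 15 (2E,4E,6E)-2,6-dimethyl-8-[(1E,6S)-2,2,6-trimethylcyclohexylidene]octa-2,4,6-trienal; 12 (triphenylphosphoranylidene)acetaldehyde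
Product: 16 (2E,4E,6E,8E)-4,8-dimethyl-10-[(1E,6S)-2,2,6-trimethylcyclohexylidene]deca-2,4,6,8-tetraenal (C21 aldehyde, CHO = C15)
Conditions: 12 (1.0 equiv), toluene, 70 °C
Reagents that add atoms: none
Why: A second neutral two-carbon Wittig homologation with the stabilised ylide, E-selective at C14'=C15', places the aldehyde carbon at C15 for the final union.

**Step 9**
Reactants: 1 2,6,6-trimethylcyclohex-2-en-1-one; 5 1,1-dimethoxy-2-methylbut-3-yn-2-ol
Product: 18 1-(3-hydroxy-4,4-dimethoxy-3-methylbut-1-yn-1-yl)-2,6,6-trimethylcyclohex-2-en-1-ol as a mixture of racemic diastereomers, via magnesium acetylide 17 (not isolated)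
Conditions: 5 (1.3 equiv), EtMgBr (2.6 equiv), THF, 0 to 40 °C; then 1, 0 °C to rt; aq. NH4Cl
Reagents that add atoms: none
Why: Alkynyl Grignard (Iotsich reagent) 1,2-addition to the enone carbonyl forms C6–C7; ketone 1 has no α-hydrogen (C1 is quaternary and C5 is sp2), so the plain magnesium acetylide made from 5 and two equivalents of EtMgBr suffices, the hard sp nucleophile prefers the carbonyl over the β-carbon, and the carbinol centres created are erased in step 10.

**Step 10**
Reactants: 18 1-(3-hydroxy-4,4-dimethoxy-3-methylbut-1-yn-1-yl)-2,6,6-trimethylcyclohex-2-en-1-ol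
Product: 20 (6E)-6-[(2E)-4,4-dimethoxy-3-methylbut-2-en-1-ylidene]-1,5,5-trimethylcyclohex-1-ene (C8 syn to the gem-dimethyl carbon), via allenol 19 (not isolated)
Conditions: LiAlH4 (4 equiv), THF, 0 °C to reflux; H2O, aq. NaOH
Reagents that add atoms: none
Why: Whiting-type reductive 1,4-elimination as in step 4 leaves the ring bond C4=C5 in place and should give the triene, whose exocyclic C6=C7 bond is expected to prefer the E geometry in which C8 avoids the in-plane C5 methyl.

**Step 11**
Reactants: 20 (6E)-6-[(2E)-4,4-dimethoxy-3-methylbut-2-en-1-ylidene]-1,5,5-trimethylcyclohex-1-ene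
Product: 21 (2E)-2-methyl-4-[(1E)-2,6,6-trimethylcyclohex-2-en-1-ylidene]but-2-enal (C14 aldehyde of ring A, CHO = C10)
Conditions: pyridinium p-toluenesulfonate (cat.), acetone/H2O, 0 °C to rt
Reagents that add atoms: water, O
Why: Mild acid hydrolysis of the allylic dimethyl acetal through a triene-stabilised oxocarbenium ion should release the conjugated aldehyde without disturbing the retro triene.

**Step 12**
Reactants: 21 (2E)-2-methyl-4-[(1E)-2,6,6-trimethylcyclohex-2-en-1-ylidene]but-2-enal; 12 (triphenylphosphoranylidene)acetaldehyde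
Product: 22 (2E,4E)-4-methyl-6-[(1E)-2,6,6-trimethylcyclohex-2-en-1-ylidene]hexa-2,4-dienal (C16 aldehyde, CHO = C12)
Conditions: 12 (1.0 equiv), toluene, 60 °C
Reagents that add atoms: none
Why: E-selective Wittig olefination with the formyl-stabilised ylide forms C10=C11 under neutral conditions.

**Step 13**
Reactants: 22 (2E,4E)-4-methyl-6-[(1E)-2,6,6-trimethylcyclohex-2-en-1-ylidene]hexa-2,4-dienal; 23 isopropenylmagnesium bromide
Product: 24 (4E,6E)-2,6-dimethyl-8-[(1E)-2,6,6-trimethylcyclohex-2-en-1-ylidene]octa-1,4,6-trien-3-ol (racemic)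
Conditions: THF, −78 to 0 °C; aq. NH4Cl
Reagents that add atoms: none
Why: Grignard 1,2-addition of a vinyl nucleophile to the polyenal carbonyl brings in C13, its methyl and C14; the racemic carbinol centre disappears in step 14.

**Step 14**
Reactants: 24 (4E,6E)-2,6-dimethyl-8-[(1E)-2,6,6-trimethylcyclohex-2-en-1-ylidene]octa-1,4,6-trien-3-ol
Product: 25 [(2E,4E,6E)-2,6-dimethyl-8-[(1E)-2,6,6-trimethylcyclohex-2-en-1-ylidene]octa-2,4,6-trien-1-yl]triphenylphosphonium bromide (C19 salt, P on C14)
Conditions: PPh3·HBr, MeOH, 0 °C to rt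
Reagents that add atoms: triphenylphosphine hydrobromide, Br.c1ccc(cc1)P(c1ccccc1)c1ccccc1
Why: Phosphonium salt formation from a vinyl carbinol with allylic transposition, the standard route to carotenoid Wittig salts, in which the delocalised polyenyl cation should be captured by PPh3 at its unhindered primary terminus C14 to leave the E C12=C13 bond.

**Step 15**
Reactants: 25 C19 phosphonium bromide of ring A; 16 (2E,4E,6E,8E)-4,8-dimethyl-10-[(1E,6S)-2,2,6-trimethylcyclohexylidene]deca-2,4,6,8-tetraenal
Product: 28 all-E (5'S,6E,6'E)-4,5'-retro-β,β-carotene (target), via ylide 26 (not isolated), via 14Z isomer 27 (not isolated)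
Conditions: NaN(SiMe3)2 (0.98 equiv per 25), THF, −78 °C; then 16, −78 °C to rt; then I2 (cat.), hexane/CH2Cl2, daylight, rt
Reagents that add atoms: none
Why: Wittig olefination of the preformed semi-stabilised ylide with the C21 aldehyde forms C14=C15 without free base near the C5'–H, and iodine-catalysed equilibration should turn the 14Z isomer and any ring-end Z isomers into the thermodynamically favoured all-E polyene; no stereocentre is formed and C5' is not touched.

**Compound list**
1 | 2,6,6-trimethylcyclohex-2-en-1-one | CC1=CCCC(C)(C)C1=O | starting material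
2 | (6S)-2,2,6-trimethylcyclohexan-1-one | O=C1[C@@H](C)CCCC1(C)C | intermediate
3 | pyruvaldehyde dimethyl acetal (1,1-dimethoxypropan-2-one) | CC(=O)C(OC)OC | starting material
4 | ethynylmagnesium bromide | C#C[Mg]Br | starting material
5 | 1,1-dimethoxy-2-methylbut-3-yn-2-ol (racemic) | C#CC(C)(O)C(OC)OC | intermediate
6 | dilithium salt of 5, lithium 4-lithio-1,1-dimethoxy-2-methylbut-3-yn-2-olate (not isolated) | COC(OC)C(C)(O[Li])C#C[Li] | intermediate
7 | dichlorocerium acetylide of lithium 1,1-dimethoxy-2-methylbut-3-yn-2-olate (not isolated) | COC(OC)C(C)(O[Li])C#C[Ce](Cl)Cl | intermediate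
8 | (6S)-1-(3-hydroxy-4,4-dimethoxy-3-methylbut-1-yn-1-yl)-2,2,6-trimethylcyclohexan-1-ol (carbinol epimers) | COC(OC)C(C)(O)C#CC1(O)[C@@H](C)CCCC1(C)C | intermediate
9 | 1,1-dimethoxy-2-methyl-4-[(6S)-2,2,6-trimethylcyclohexylidene]but-3-en-2-ol (allenol, not isolated) | COC(OC)C(C)(O)C=C=C1[C@@H](C)CCCC1(C)C | intermediate
10 | (1E,6S)-1-[(2E)-4,4-dimethoxy-3-methylbut-2-en-1-ylidene]-2,2,6-trimethylcyclohexane | COC(OC)/C(C)=C/C=C1\[C@@H](C)CCCC1(C)C | intermediate
11 | (2E)-2-methyl-4-[(1E,6S)-2,2,6-trimethylcyclohexylidene]but-2-enal | O=C/C(C)=C/C=C1\[C@@H](C)CCCC1(C)C | intermediate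
12 | (triphenylphosphoranylidene)acetaldehyde | O=CC=P(c1ccccc1)(c1ccccc1)c1ccccc1 | starting material
13 | (2E,4E)-4-methyl-6-[(1E,6S)-2,2,6-trimethylcyclohexylidene]hexa-2,4-dienal | O=C/C=C/C(C)=C/C=C1\[C@@H](C)CCCC1(C)C | intermediate
14 | 2-(triphenylphosphoranylidene)propanal | CC(C=O)=P(c1ccccc1)(c1ccccc1)c1ccccc1 | starting material
15 | (2E,4E,6E)-2,6-dimethyl-8-[(1E,6S)-2,2,6-trimethylcyclohexylidene]octa-2,4,6-trienal | O=C/C(C)=C/C=C/C(C)=C/C=C1\[C@@H](C)CCCC1(C)C | intermediate
16 | (2E,4E,6E,8E)-4,8-dimethyl-10-[(1E,6S)-2,2,6-trimethylcyclohexylidene]deca-2,4,6,8-tetraenal | O=C/C=C/C(C)=C/C=C/C(C)=C/C=C1\[C@@H](C)CCCC1(C)C | intermediate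
17 | bis(bromomagnesium) derivative of 5, bromomagnesium 4-(bromomagnesio)-1,1-dimethoxy-2-methylbut-3-yn-2-olate (not isolated) | COC(OC)C(C)(O[Mg]Br)C#C[Mg]Br | intermediate
18 | 1-(3-hydroxy-4,4-dimethoxy-3-methylbut-1-yn-1-yl)-2,6,6-trimethylcyclohex-2-en-1-ol (racemic diastereomers) | COC(OC)C(C)(O)C#CC1(O)C(C)=CCCC1(C)C | intermediate
19 | 1,1-dimethoxy-2-methyl-4-(2,6,6-trimethylcyclohex-2-en-1-ylidene)but-3-en-2-ol (allenol, not isolated) | COC(OC)C(C)(O)C=C=C1C(C)=CCCC1(C)C | intermediate
20 | (6E)-6-[(2E)-4,4-dimethoxy-3-methylbut-2-en-1-ylidene]-1,5,5-trimethylcyclohex-1-ene | COC(OC)/C(C)=C/C=C1/C(C)=CCCC1(C)C | intermediate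
21 | (2E)-2-methyl-4-[(1E)-2,6,6-trimethylcyclohex-2-en-1-ylidene]but-2-enal | O=C/C(C)=C/C=C1/C(C)=CCCC1(C)C | intermediate
22 | (2E,4E)-4-methyl-6-[(1E)-2,6,6-trimethylcyclohex-2-en-1-ylidene]hexa-2,4-dienal | O=C/C=C/C(C)=C/C=C1/C(C)=CCCC1(C)C | intermediate
23 | isopropenylmagnesium bromide | CC(=C)[Mg]Br | starting material
24 | (4E,6E)-2,6-dimethyl-8-[(1E)-2,6,6-trimethylcyclohex-2-en-1-ylidene]octa-1,4,6-trien-3-ol (racemic) | C=C(C)C(O)/C=C/C(C)=C/C=C1/C(C)=CCCC1(C)C | intermediate
25 | [(2E,4E,6E)-2,6-dimethyl-8-[(1E)-2,6,6-trimethylcyclohex-2-en-1-ylidene]octa-2,4,6-trien-1-yl]triphenylphosphonium bromide | [Br-].c1ccccc1[P+](c1ccccc1)(c1ccccc1)C/C(C)=C/C=C/C(C)=C/C=C1/C(C)=CCCC1(C)C | intermediate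
26 | ylide of 25 (not isolated) | c1ccccc1P(c1ccccc1)(c1ccccc1)=C/C(C)=C/C=C/C(C)=C/C=C1/C(C)=CCCC1(C)C | intermediate
27 | (14Z)-isomer of the target (not isolated) | CC1=CCCC(C)(C)\C1=C/C=C(C)/C=C/C=C(C)/C=C\C=C\C(C)=C\C=C\C(C)=C\C=C1/[C@@H](C)CCCC1(C)C | intermediate
28 | all-E (5'S,6E,6'E)-4,5'-retro-β,β-carotene | CC1=CCCC(C)(C)\C1=C/C=C(C)/C=C/C=C(C)/C=C/C=C/C(C)=C/C=C/C(C)=C/C=C1\[C@@H](C)CCCC1(C)C | target

**Step count.** Total: 15 steps. Longest linear sequence: 8 steps (1, 3, 4, 5, 6, 7, 8, 15; the ring A branch 2, 9, 10, 11, 12, 13, 14, 15 is equally long).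

**Steps most likely to fail**

Step 3 (key step). Proton abstraction from C5' may outrun carbonyl addition, returning partly racemised ketone, or the alkoxide-bearing cerium reagent may aggregate and add sluggishly. The fallback sets out from 2 and builds the yne-diol in the opposite order. Ketone 2 would first take up the smallest carbon nucleophile, ethynylmagnesium bromide 4 (THF, CeCl3, 0 °C), an addition well known for this ketone, to give (6S)-1-ethynyl-2,2,6-trimethylcyclohexan-1-ol F1. F1 would then be doubly deprotonated (n-BuLi, THF, −78 °C, CeCl3) and added to the unhindered ketone 3, so that the second bond (C8'–C9') is made where crowding is absent. This comes back to the route at 8.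

Step 1. The enzyme may bind the enone in the opposite orientation and protonate the other face of C2, or turn over slowly because of the gem-dimethyl group beside the carbonyl. The fallback sets out from 1 and replaces biocatalysis by enantioselective protonation. Conjugate reduction with LiBH(s-Bu)3 (THF, −78 °C) and trapping of the enolate with Me3SiCl would give trimethyl[(2,6,6-trimethylcyclohex-1-en-1-yl)oxy]silane F2, the only possible enol ether. Protonation of F2 with the SnCl4 complex of enantiopure BINOL (toluene, −78 °C; the BINOL enantiomer chosen for the (S)-product) comes back to the route at 2.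

Step 4. The reduction may stop after the first hydride delivery or at the allenol, or hydride may over-reduce the diene. The fallback sets out from 8 and separates reduction from deoxygenation. LiAlH4 at 0 °C to rt without heating would be stopped at the trans-hydroalumination stage to give (6S)-1-[(1E)-3-hydroxy-4,4-dimethoxy-3-methylbut-1-en-1-yl]-2,2,6-trimethylcyclohexan-1-ol F3. Low-valent titanium made from TiCl3 and LiAlH4 (THF, rt to reflux) would then effect the known reductive 1,4-elimination of the 2-ene-1,4-diol, again without a cation at C6'. This comes back to the route at 10.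

**Further compounds**
F1 | step 3 | (6S)-1-ethynyl-2,2,6-trimethylcyclohexan-1-ol | C#CC1(O)[C@@H](C)CCCC1(C)C
F2 | step 1 | trimethyl[(2,6,6-trimethylcyclohex-1-en-1-yl)oxy]silane | CC1=C(O[Si](C)(C)C)C(C)(C)CCC1
F3 | step 4 | (6S)-1-[(1E)-3-hydroxy-4,4-dimethoxy-3-methylbut-1-en-1-yl]-2,2,6-trimethylcyclohexan-1-ol | COC(OC)C(C)(O)/C=C/C1(O)[C@@H](C)CCCC1(C)C
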